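**Retrosynthetic overview**
1. Bisnorstriatol is C2-symmetric: two 3,5-dihydroxyphenyl rings sit on C1 and C14 of an unbranched tetradecane chain, and the C7–C8 bond lies at its midpoint. That bond is the key disconnection, formed by anodic decarboxylative homocoupling (Kolbe electrolysis) of two 7-arylheptyl radicals from 8-aryloctanoic acid 6, a union of two primary carbons of like polarity.
2. Half-acid 6 comes from hydrogenation of the Wittig product of aldehyde 2 and the ylide of the commercial C7 phosphonium salt 3 (benzylic C–C bond).
3. The four phenols are carried as tosylates from step 1. These tolerate the ylide and H2/Pd, and they make the rings electron-poor enough to survive the anode; hydroxide removes them at the end.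
4. No ring is formed (both benzene rings are bought as 3,5-dihydroxybenzaldehyde) and no stereocentre has to be set.

Key step: step 4

Remark: the target has no stereocentre and is achiral, so the demand for a single enantiomer is met without any enantiocontrol. Ts = 4-methylbenzenesulfonyl, and "tosyloxy" = 4-methylbenzenesulfonyloxy.

**Route**

Step 1
Reactants: 1 3,5-dihydroxybenzaldehyde
Product: 2 3,5-bis(tosyloxy)benzaldehyde
Conditions: TsCl (2.3 equiv), Et3N (3 equiv), DMAP (5 mol%), CH2Cl2, 0 °C → rt
Reagents that add atoms: p-toluenesulfonyl chloride (TsCl), Cc1ccc(cc1)S(=O)(=O)Cl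
Why: DMAP-catalysed O-sulfonylation of both phenols is fast and leaves the aldehyde untouched, and it installs a phenol protecting group that is stable to ylides and hydrogenation and is electron-withdrawing.

Step 2
Reactants: 2 3,5-bis(tosyloxy)benzaldehyde; 3 (6-carboxyhexyl)triphenylphosphonium bromide
Product: 5 (Z)-8-[3,5-bis(tosyloxy)phenyl]oct-7-enoic acid, via sodium carboxylate ylide 4 (not isolated)
Conditions: 3 (1.25 equiv), NaHMDS (2.45 equiv), THF, 0 °C; then 2, −78 °C → rt; 1 M HCl work-up
Reagents that add atoms: none
Why: Wittig olefination with the non-stabilised, carboxylate-bearing ylide should add to the strongly electrophilic aldehyde at −78 °C faster than it attacks a sulfonate sulfur, giving mainly the Z-alkene, whose geometry is of no consequence because the double bond is removed in step 3.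

Step 3
Reactants: 5 (Z)-8-[3,5-bis(tosyloxy)phenyl]oct-7-enoic acid
Product: 6 8-[3,5-bis(tosyloxy)phenyl]octanoic acid
Conditions: H2 (1 atm), 10% Pd/C, EtOAc, rt
Reagents that add atoms: none
Why: Heterogeneous catalytic hydrogenation of the disubstituted styrenic alkene (either isomer) at 1 atm should leave the aryl sulfonates, the arene rings and the carboxylic acid unchanged.

Step 4
Reactants: 6 8-[3,5-bis(tosyloxy)phenyl]octanoic acid (two molecules)
Product: 9 1,14-bis[3,5-bis(tosyloxy)phenyl]tetradecane, via potassium carboxylate 7 (not isolated), via 7-arylheptyl radical 8 (not isolated)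
Conditions: KOH (0.1 equiv), MeOH/acetone 3:1, undivided cell, smooth Pt anode/Pt cathode, constant current ca. 0.2 A cm−2, 40 °C, until the electrolyte turns weakly basic
Reagents that add atoms: none
Why: Kolbe electrolysis: carboxylate 7, adsorbed on the platinum anode, is oxidised by one electron to the acyloxy radical, which loses CO2 to give the unstabilised primary radical 8, and at high current density two such radicals combine at the electrode surface to form the C7–C8 bond of the tetradecane chain. The closest known reaction type is the anodic decarboxylative homodimerisation of unbranched ω-aryl- and ω-functionalised alkanoic acids to symmetric long-chain compounds, for which platinum, methanol, partial neutralisation and high current density are the standard conditions. No ring is closed and no stereocentre is formed, and because both partners are the same radical there is no cross-coupling statistics to manage. The step needs oxidation of the carboxylate in preference to the two arene rings: the sulfonyloxy groups are net electron-withdrawing, so each ring should be harder to oxidise than a plain phenyl group, which Kolbe conditions tolerate, whereas methyl or benzyl ethers of the resorcinol would be expected to oxidise below the Kolbe potential. It also needs radical coupling to win over two-electron oxidation to the cation (Hofer–Moest pathway) and over disproportionation, and a primary radical seven carbons away from the ring, without α-branching or a stabilising substituent, in a weakly acidic medium free of foreign anions, is the substrate class that favours the dimer.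

Step 5
Reactants: 9 1,14-bis[3,5-bis(tosyloxy)phenyl]tetradecane
Product: 10 bisnorstriatol [1,14-bis(3,5-dihydroxyphenyl)tetradecane]
Conditions: KOH (20 equiv), 1,4-dioxane/H2O 2:1, 95 °C, Ar (degassed); then 2 M HCl
Reagents that add atoms: none
Why: Hydroxide should attack the sulfonyl sulfur of each aryl tosylate with S–O cleavage (the phenol oxygen stays on the ring), the alcohol-free medium avoids formation of an alkyl tosylate that could O-alkylate the phenoxides, and the inert atmosphere protects the resorcinolate from air oxidation.

**Compound list**
1 | 3,5-dihydroxybenzaldehyde | O=Cc1cc(O)cc(O)c1 | starting material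
2 | 3,5-bis(tosyloxy)benzaldehyde | O=Cc1cc(OS(=O)(=O)c2ccc(C)cc2)cc(OS(=O)(=O)c2ccc(C)cc2)c1 | intermediate
3 | (6-carboxyhexyl)triphenylphosphonium bromide | OC(=O)CCCCCC[P+](c1ccccc1)(c1ccccc1)c1ccccc1.[Br-] | starting material
4 | sodium 7-(triphenylphosphoranylidene)heptanoate (carboxylate ylide) | [Na+].[O-]C(=O)CCCCCC=P(c1ccccc1)(c1ccccc1)c1ccccc1 | intermediate (not isolated)
5 | (Z)-8-[3,5-bis(tosyloxy)phenyl]oct-7-enoic acid (major isomer; the E isomer converges in step 3) | OC(=O)CCCCC/C=C\c1cc(OS(=O)(=O)c2ccc(C)cc2)cc(OS(=O)(=O)c2ccc(C)cc2)c1 | intermediate
6 | 8-[3,5-bis(tosyloxy)phenyl]octanoic acid | OC(=O)CCCCCCCc1cc(OS(=O)(=O)c2ccc(C)cc2)cc(OS(=O)(=O)c2ccc(C)cc2)c1 | intermediate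
7 | potassium 8-[3,5-bis(tosyloxy)phenyl]octanoate | [K+].[O-]C(=O)CCCCCCCc1cc(OS(=O)(=O)c2ccc(C)cc2)cc(OS(=O)(=O)c2ccc(C)cc2)c1 | intermediate (not isolated)
8 | 7-[3,5-bis(tosyloxy)phenyl]heptyl radical | [CH2]CCCCCCc1cc(OS(=O)(=O)c2ccc(C)cc2)cc(OS(=O)(=O)c2ccc(C)cc2)c1 | intermediate (not isolated)
9 | 1,14-bis[3,5-bis(tosyloxy)phenyl]tetradecane | Cc1ccc(cc1)S(=O)(=O)Oc1cc(OS(=O)(=O)c2ccc(C)cc2)cc(CCCCCCCCCCCCCCc2cc(OS(=O)(=O)c3ccc(C)cc3)cc(OS(=O)(=O)c3ccc(C)cc3)c2)c1 | intermediate
10 | bisnorstriatol, 1,14-bis(3,5-dihydroxyphenyl)tetradecane | Oc1cc(O)cc(CCCCCCCCCCCCCCc2cc(O)cc(O)c2)c1 | target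

**Totals**
Total step count: 5. Longest linear sequence: 5 steps (1 → 2 → 5 → 6 → 9 → 10).

**Steps most likely to fail, with fallbacks**

1. Step 4 (Kolbe dimerisation). What may go wrong: over-oxidation of the alkyl radical to the cation with ether and alkene formation, radical disproportionation, or passivation of the anode by the sparingly soluble dimer, so that current is spent without productive coupling. The fallback gives up the dimerisation for a two-directional chain extension and sets out from 2. Commercial 1,12-dibromododecane and triphenylphosphine (DMF, 120 °C) should give dodecane-1,12-diylbis(triphenylphosphonium) dibromide F1. Double deprotonation (NaHMDS, THF, 0 °C) should give the bis-ylide 1,12-bis(triphenylphosphoranylidene)dodecane F2, which is not isolated. At −78 °C → rt it should take up two molecules of 2 in a double Wittig reaction to give (1Z,13Z)-1,14-bis[3,5-bis(tosyloxy)phenyl]tetradeca-1,13-diene F3, the alkene geometry being irrelevant. Hydrogenation (H2, Pd/C, EtOAc/THF) should then give 9, where the route is rejoined before step 5.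

2. Step 2 (Wittig olefination). What may go wrong: attack of the ylide or of residual amide base on a sulfonyl sulfur, that is, loss or transfer of the tosyl protecting groups in competition with olefination, or sluggish reaction of the poorly soluble dianionic ylide. The fallback moves the sulfonylation behind the basic step; it sets out from 3 and needs neither 1 nor 2. Ylide 4, made from 3 as in step 2, is combined with commercial 3,5-dimethoxybenzaldehyde, which carries no sulfonate, to give (Z)-8-(3,5-dimethoxyphenyl)oct-7-enoic acid F4. Hydrogenation (H2, Pd/C, EtOAc) should give 8-(3,5-dimethoxyphenyl)octanoic acid F5. Demethylation (BBr3, CH2Cl2, −78 °C → rt, aqueous work-up) should give 8-(3,5-dihydroxyphenyl)octanoic acid F6. Tosylation of both phenols under Schotten–Baumann conditions (TsCl, aq. NaOH/THF, 0 °C, then HCl; any mixed anhydride at the carboxyl group is hydrolysed in the aqueous base) should give 6, where the route is rejoined before step 4.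

3. Step 5 (fourfold detosylation). What may go wrong: incomplete cleavage of the four sulfonates because the lipophilic tetratosylate dissolves poorly in aqueous base, and air oxidation of the electron-rich resorcinolate during prolonged heating. The fallback replaces nucleophilic hydrolysis by reductive S–O cleavage through electron transfer. It sets out from 9 and comes back at 10: magnesium turnings in MeOH/THF at rt (sonication), followed by dilute HCl, should reduce each arenesulfonyl group to the sulfinate and release the phenols under much milder, non-hydrolytic conditions. No new compound is formed on the way (F0).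

**Further compounds**
F1 | step 4 | dodecane-1,12-diylbis(triphenylphosphonium) dibromide | [Br-].[Br-].c1ccc(cc1)[P+](c1ccccc1)(c1ccccc1)CCCCCCCCCCCC[P+](c1ccccc1)(c1ccccc1)c1ccccc1
F2 | step 4 | 1,12-bis(triphenylphosphoranylidene)dodecane (bis-ylide, not isolated) | c1ccc(cc1)P(c1ccccc1)(c1ccccc1)=CCCCCCCCCCCC=P(c1ccccc1)(c1ccccc1)c1ccccc1
F3 | step 4 | (1Z,13Z)-1,14-bis[3,5-bis(tosyloxy)phenyl]tetradeca-1,13-diene | Cc1ccc(cc1)S(=O)(=O)Oc1cc(OS(=O)(=O)c2ccc(C)cc2)cc(/C=C\CCCCCCCCCC/C=C\c2cc(OS(=O)(=O)c3ccc(C)cc3)cc(OS(=O)(=O)c3ccc(C)cc3)c2)c1
F4 | step 2 | (Z)-8-(3,5-dimethoxyphenyl)oct-7-enoic acid | COc1cc(OC)cc(/C=C\CCCCCC(O)=O)c1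
F5 | step 2 | 8-(3,5-dimethoxyphenyl)octanoic acid | COc1cc(OC)cc(CCCCCCCC(O)=O)c1
F6 | step 2 | 8-(3,5-dihydroxyphenyl)octanoic acid | Oc1cc(O)cc(CCCCCCCC(O)=O)c1
F0 | step 5 | none | none
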